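In a one-step world, with a reagent in excess, one clock would do. Here J meets Q to give D and the by-product E, then D turns into L, so there are two clocks.

common to all: time 12 s
- winter: J 0.50 mM; Q 1.25 mM (fed, over 5.0 s); temperature 40 °C; all else is in the flask from the start; the feed brings no volume worth counting
- autumn: J 0.50 mM; Q 1.25 mM; temperature 40 °C; everything together at the start
- noon: J 0.50 mM; Q 1.25 mM (fed, over 5.0 s); the addition at 0 °C, then warmed to 40 °C; the feed brings no volume worth counting
- summer: J 0.50 mM (fed, over 5.0 s); Q 1.25 mM; temperature 40 °C; all else is in the flask from the start; the feed brings no volume worth counting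

1. the flask that comes out highest in amount of L, in percent of the J charged, or "all alike" when all lie within 1.5 percentage points (winter / autumn / noon / summer / all alike)
2. L at the end, in percent of the J charged, winter
3. L at the end, in percent of the J charged, autumn
4. L at the end, in percent of the J charged, noon
5. L at the end, in percent of the J charged, summer

    J + Q → D + E (k1 = 265 M⁻¹ s⁻¹, Ea1 = 38.0 kJ mol⁻¹)
    D → L (k2 = 0.102 s⁻¹, Ea2 = 93.0 kJ mol⁻¹)
    X ⇌ E, rate k3*(cs3 - [E]) while solid is left; crystals form when [E] > cs3 (cs3 = 0.35 mM, k3 = 44.9 s⁻¹)
    (constants at 40 °C)

- for E the X are counted in
- as a solid, counted per litre of solution: X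
- all constants are for 40 °C and move with temperature by the activation energies

Q is not constant. In autumn it falls from 1.25 mM towards 0.750 mM, a fall I can reckon from the charges, so I freeze it at the midpoint, 1.00 mM. That makes the first step pseudo-first-order, and the frozen lifetime of J, the reciprocal of the first rate constant 265 M⁻¹ s⁻¹ times this frozen Q, is 3.77 s. The lifetime of D at 40 °C is 9.80 s, which is 2.60 times as long, so the two times are of like size and I keep both.

With these two times, two first-order steps in a row give L at 12 s in autumn as 54.8 %. A steady feed delays its material by 2.50 s on average, so I take that off the clock for winter and summer and get 43.4 % for both. For noon I assume, as a rough step, that the cold feed counts for nothing, which leaves 7.00 s and 30.2 %. My order is autumn, then the two fed flasks, then noon.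

The forecast names autumn, with 44.2 % for winter, 54.6 % for autumn, 32.4 % for noon and 43.3 % for summer, on the ground that “Feeding delays D formation”.

The simulation gives autumn, with 44.2 % for winter, 54.6 % for autumn, 32.4 % for noon and 43.3 % for summer.

My noon figure of 30.2 % is the one that stands furthest off. Autumn's lead goes with the feed: winter dosed over 0.500 s reaches 53.6 %. In noon, J stands at 15.5 % at the end, and the frozen lifetime over the warm 7.00 s gives 15.6 %.

Now take the neighbour with 1.2 mM of J. Q freezes at 0.650 mM, the lifetime becomes 5.81 s, and J left should be 30.0 %. The computed value is 28.3 %.

The numbers of this flask belong to no real substance; the flask was simulated.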